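**Assumption:** (R)-3-hydroxy-γ-butyrolactone (1), 3,4-dimethoxybenzyl bromide (2), syringyl alcohol (5) and the benzoxazolium salt 7 are taken as catalogue items.

## Retrosynthetic overview

1. Target 13 ⇐ diol 11 by O-acetylation of the two primary alcohols only; 11 ⇐ trans-lactone 10 by hydride reduction.
2. 10 ⇐ hydroxy lactone 4 + syringyl p-quinone methide 9: the lactone C4–CH2Ar bond is made by a photoredox deoxygenative radical 1,6-addition, trans to the C3 benzyl group.
3. 4 ⇐ (R)-3-hydroxy-γ-butyrolactone 1 + bromide 2 by trans-selective dianion alkylation. The bought carbinol centre sets C3, C3 then sets C4, and the carbinol centre itself is erased.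
4. 9 ⇐ benzylic acetate 6 ⇐ syringyl alcohol 5.
5. No ring is formed: the lactone ring is bought in 1, serves as the stereochemical template and is opened at the end; both arenes are bought.

## Route

Step 1
Reactants: 1 (R)-4-hydroxydihydrofuran-2(3H)-one; 2 3,4-dimethoxybenzyl bromide
Product: 4 (3R,4R)-3-(3,4-dimethoxybenzyl)-4-hydroxydihydrofuran-2(3H)-one (trans), via dilithium alkoxide–enolate of 1 3 (not isolated)
Conditions: LDA (2.05 equiv), THF, −78 °C, 1 h; then 2 (1.1 equiv), DMPU, −78 → −40 °C; aq NH4Cl; chromatography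
Reagents that add atoms: 2 3,4-dimethoxybenzyl bromide, COc1ccc(CBr)cc1OC
Why: Fráter–Seebach-type alkylation of the alkoxide–enolate dianion: the C4–OLi group shields its own face of the planar lactone enolate, so the bromide enters anti and sets C3 as R (trans), while oxide is too poor a leaving group for E1cB loss; the minor cis isomer is removed here because it would carry through to the enantiomeric series.

Step 2
Reactants: 5 4-(hydroxymethyl)-2,6-dimethoxyphenol (syringyl alcohol)
Product: 6 4-hydroxy-3,5-dimethoxybenzyl acetate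
Conditions: AcOH (1.5 equiv), PPh3 (1.2 equiv), DIAD (1.2 equiv), THF, 0 °C → rt
Reagents that add atoms: acetic acid, CC(=O)O
Why: Chemoselective Mitsunobu esterification: only the benzylic alcohol is activated as the oxyphosphonium ion and is displaced by acetate (AcOH pKa 4.8 against about 10 for the hindered phenol), so the phenol stays free; no stereocentre is involved.

Step 3
Reactants: 4 (3R,4R)-3-(3,4-dimethoxybenzyl)-4-hydroxydihydrofuran-2(3H)-one; 6 4-hydroxy-3,5-dimethoxybenzyl acetate; 7 5,7-di-tert-butyl-3-phenylbenzo[d]oxazol-3-ium tetrafluoroborate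
Product: 10 (3R,4R)-3-(3,4-dimethoxybenzyl)-4-(4-hydroxy-3,5-dimethoxybenzyl)dihydrofuran-2(3H)-one (trans), via benzoxazoline (NHC–alcohol) adduct of 4 8 (not isolated), via 2,6-dimethoxy-4-methylidenecyclohexa-2,5-dien-1-one 9 (not isolated)
Conditions: (i) 7 (1.1 equiv), pyridine (1.1 equiv), MTBE, rt, 15 min; (ii) 6 (2 equiv), [Ir(dF(CF3)ppy)2(dtbbpy)]PF6 (1 mol %), 2,4,6-collidine (2 equiv), n-Bu4NOAc (20 mol %), 4 Å MS, DMA/MTBE, 450 nm LEDs, N2, rt
Reagents that add atoms: 6 4-hydroxy-3,5-dimethoxybenzyl acetate, CC(=O)OCc1cc(OC)c(O)c(OC)c1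
Why: Proposed new method: the excited Ir(III) catalyst oxidises the N-aryl aminal 8, and deprotonation then β-scission expels the benzoxazolone and leaves the secondary C4 lactone radical; this nucleophilic radical adds to the unhindered exocyclic CH2 of p-quinone methide 9 (released slowly from 6 by phenoxide-triggered 1,6-loss of acetate, each turnover's product phenoxide acting as the base for the next release) on the face anti to the C3 benzyl group, which sets C4 as R (1,2-induction on a five-membered-ring radical, trans expected ≥8:1), and the aromatised phenoxyl radical is reduced by Ir(II) and protonated to the free phenol in a redox-neutral cycle; the closest known reaction types are the deoxygenative Giese addition of benzoxazolium-activated alcohols to Michael acceptors and photoredox radical 1,6-additions to isolable 2,6-di-tert-butyl-7-aryl p-quinone methides, and what is new is a transient, unsubstituted, non-tert-butylated p-quinone methide as acceptor for an alcohol-derived radical under substrate stereocontrol.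

Step 4
Reactants: 10 (3R,4R)-3-(3,4-dimethoxybenzyl)-4-(4-hydroxy-3,5-dimethoxybenzyl)dihydrofuran-2(3H)-one
Product: 11 (2R,3R)-2-(3,4-dimethoxybenzyl)-3-(4-hydroxy-3,5-dimethoxybenzyl)butane-1,4-diol
Conditions: LiAlH4 (3 equiv), THF, 0 °C → rt; Rochelle salt work-up (acid-free)
Reagents that add atoms: none
Why: Lithium aluminium hydride reduction of the lactone to the 1,4-diol; the phenol is only deprotonated, and both stereocentres are untouched because hydride addition outruns enolisation of the trans lactone, which is the thermodynamic isomer in any case.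

Step 5
Reactants: 11 (2R,3R)-2-(3,4-dimethoxybenzyl)-3-(4-hydroxy-3,5-dimethoxybenzyl)butane-1,4-diol
Product: 13 Justin C, (2R,3R)-2-(3,4-dimethoxybenzyl)-3-(4-hydroxy-3,5-dimethoxybenzyl)butane-1,4-diyl diacetate, via (2R,3R)-2-(4-acetoxy-3,5-dimethoxybenzyl)-3-(3,4-dimethoxybenzyl)butane-1,4-diyl diacetate 12 (not isolated)
Conditions: Ac2O (4 equiv), pyridine, DMAP (5 mol %), CH2Cl2, rt; aq NaHCO3 wash; then crude 12, pyrrolidine (3 equiv), CH2Cl2, 0 °C → rt, 30 min
Reagents that add atoms: acetic anhydride, CC(=O)OC(C)=O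
Why: Exhaustive acetylation followed by chemoselective aminolysis: aryl acetates are cleaved by pyrrolidine within minutes whereas primary alkyl acetates survive for hours, so only the phenolic acetate is removed; no stereocentre is touched.

## Compound list

1 | (R)-4-hydroxydihydrofuran-2(3H)-one [(R)-3-hydroxy-γ-butyrolactone] | O=C1OC[C@H](O)C1 | starting material
2 | 3,4-dimethoxybenzyl bromide | COc1ccc(CBr)cc1OC | starting material
3 | dilithium alkoxide–enolate of 1 | [Li+].[Li+].[O-]C1=C[C@@H]([O-])CO1 | intermediate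
4 | (3R,4R)-3-(3,4-dimethoxybenzyl)-4-hydroxydihydrofuran-2(3H)-one | O=C1OC[C@H](O)[C@H]1Cc1ccc(OC)c(OC)c1 | intermediate
5 | 4-(hydroxymethyl)-2,6-dimethoxyphenol (syringyl alcohol) | COc1cc(CO)cc(OC)c1O | starting material
6 | 4-hydroxy-3,5-dimethoxybenzyl acetate | CC(=O)OCc1cc(OC)c(O)c(OC)c1 | intermediate
7 | 5,7-di-tert-butyl-3-phenylbenzo[d]oxazol-3-ium tetrafluoroborate | CC(C)(C)c1cc(C(C)(C)C)c2oc[n+](-c3ccccc3)c2c1.F[B-](F)(F)F | starting material
8 | (3R,4R)-4-[(5,7-di-tert-butyl-3-phenyl-2,3-dihydrobenzo[d]oxazol-2-yl)oxy]-3-(3,4-dimethoxybenzyl)dihydrofuran-2(3H)-one (aminal carbon unassigned) | CC(C)(C)c1cc(C(C)(C)C)c2OC(O[C@H]3COC(=O)[C@@H]3Cc4ccc(OC)c(OC)c4)N(c5ccccc5)c2c1 | intermediate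
9 | 2,6-dimethoxy-4-methylidenecyclohexa-2,5-dien-1-one (syringyl p-quinone methide) | C=C1C=C(OC)C(=O)C(OC)=C1 | intermediate
10 | (3R,4R)-3-(3,4-dimethoxybenzyl)-4-(4-hydroxy-3,5-dimethoxybenzyl)dihydrofuran-2(3H)-one | O=C1OC[C@H](Cc2cc(OC)c(O)c(OC)c2)[C@H]1Cc3ccc(OC)c(OC)c3 | intermediate
11 | (2R,3R)-2-(3,4-dimethoxybenzyl)-3-(4-hydroxy-3,5-dimethoxybenzyl)butane-1,4-diol | COc1ccc(C[C@@H](CO)[C@H](CO)Cc2cc(OC)c(O)c(OC)c2)cc1OC | intermediate
12 | (2R,3R)-2-(4-acetoxy-3,5-dimethoxybenzyl)-3-(3,4-dimethoxybenzyl)butane-1,4-diyl diacetate | COc1ccc(C[C@@H](COC(C)=O)[C@H](COC(C)=O)Cc2cc(OC)c(OC(C)=O)c(OC)c2)cc1OC | intermediate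
13 | Justin C, (2R,3R)-2-(3,4-dimethoxybenzyl)-3-(4-hydroxy-3,5-dimethoxybenzyl)butane-1,4-diyl diacetate | COc1ccc(C[C@@H](COC(C)=O)[C@H](COC(C)=O)Cc2cc(OC)c(O)c(OC)c2)cc1OC | target

## Step count and risk

Total steps: 5. Longest linear sequence: 4 (steps 1, 3, 4, 5); step 2 is a one-step side branch.

Three steps most likely to fail, in order: step 3, step 2, step 1.

**Step 3 (proposed new step).** Risks are competing oxidation of the phenols by the photocatalyst, oligomerisation of 9, and a modest trans:cis ratio. The fallback uses only known lignan chemistry, sets out from 2 and comes back at 10. Diethyl malonate and (R)-epichlorohydrin (NaOEt, EtOH, reflux) give ethyl (1S,5R)-2-oxo-3-oxabicyclo[3.1.0]hexane-1-carboxylate F1. Commercial 4-bromo-2,6-dimethoxyphenol is benzylated (BnBr, K2CO3, DMF) to 2-(benzyloxy)-5-bromo-1,3-dimethoxybenzene F2, which is converted (Mg, THF) into [4-(benzyloxy)-3,5-dimethoxyphenyl]magnesium bromide F3. Copper-catalysed opening of the activated cyclopropane of F1 by F3 (CuI 10 mol %, THF, −30 °C) gives ethyl (4R)-4-[4-(benzyloxy)-3,5-dimethoxybenzyl]-2-oxotetrahydrofuran-3-carboxylate F4, with the epichlorohydrin stereocentre now at C4. Krapcho dealkoxycarbonylation (LiCl, wet DMSO, 140 °C) gives (4R)-4-[4-(benzyloxy)-3,5-dimethoxybenzyl]dihydrofuran-2(3H)-one F5. Enolate alkylation (LiHMDS, THF, −78 °C) with 2 enters anti to the C4 substituent and gives (3R,4R)-4-[4-(benzyloxy)-3,5-dimethoxybenzyl]-3-(3,4-dimethoxybenzyl)dihydrofuran-2(3H)-one F6. Hydrogenolysis (H2, Pd/C, EtOAc) gives 10.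

**Step 2.** Acetate 6 is a labile quinone methide precursor and may oligomerise during the Mitsunobu reaction or on silica. The fallback changes the leaving group and the way it is installed; it sets out from 5 and comes back at 9. Acid-mediated substitution of 5 with sodium benzenesulfinate (aq HCO2H, rt) gives the crystalline, bench-stable sulfone 2,6-dimethoxy-4-[(phenylsulfonyl)methyl]phenol F11. In step 3, K2CO3 in MTBE-rich solvent (in place of collidine) releases 9 from F11, and the sparingly soluble sulfinate salt stays largely out of solution.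

**Step 1.** Risks are moderate yield, C,C-dialkylation, and any cis isomer, which would erode the final ee. The fallback replaces the lactone dianion by an acyclic chelated dianion of the cheap L-malate; it sets out from 2 and comes back at 10. Fráter–Seebach alkylation of diethyl (S)-malate (LiHMDS 2.1 equiv, THF, −78 → −20 °C) with 2 gives erythro diethyl (2S,3R)-3-(3,4-dimethoxybenzyl)-2-hydroxysuccinate F7 (minor threo isomer removed). Hydroxyl-directed reduction of the ester next to the carbinol (BH3·SMe2, cat. NaBH4, THF) gives ethyl (2R,3S)-2-(3,4-dimethoxybenzyl)-3,4-dihydroxybutanoate F8. Lactonisation (cat. TsOH, CH2Cl2) gives (3R,4S)-3-(3,4-dimethoxybenzyl)-4-hydroxydihydrofuran-2(3H)-one F9, the C4 epimer of 4 with the same (R) benzyl-bearing centre. Because C4 becomes a planar radical, F9 is put through the step 3 conditions unchanged, via its benzoxazoline adduct (3R,4S)-4-[(5,7-di-tert-butyl-3-phenyl-2,3-dihydrobenzo[d]oxazol-2-yl)oxy]-3-(3,4-dimethoxybenzyl)dihydrofuran-2(3H)-one F10, and gives 10.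

## Further compounds

F1 | step 3 | ethyl (1S,5R)-2-oxo-3-oxabicyclo[3.1.0]hexane-1-carboxylate | CCOC(=O)[C@]12C[C@H]1COC2=O
F2 | step 3 | 2-(benzyloxy)-5-bromo-1,3-dimethoxybenzene | COc1cc(Br)cc(OC)c1OCc1ccccc1
F3 | step 3 | [4-(benzyloxy)-3,5-dimethoxyphenyl]magnesium bromide | COc1cc([Mg]Br)cc(OC)c1OCc1ccccc1
F4 | step 3 | ethyl (4R)-4-[4-(benzyloxy)-3,5-dimethoxybenzyl]-2-oxotetrahydrofuran-3-carboxylate (C3 epimers) | CCOC(=O)C1C(=O)OC[C@@H]1Cc1cc(OC)c(OCc2ccccc2)c(OC)c1
F5 | step 3 | (4R)-4-[4-(benzyloxy)-3,5-dimethoxybenzyl]dihydrofuran-2(3H)-one | O=C1C[C@@H](Cc2cc(OC)c(OCc3ccccc3)c(OC)c2)CO1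
F6 | step 3 | (3R,4R)-4-[4-(benzyloxy)-3,5-dimethoxybenzyl]-3-(3,4-dimethoxybenzyl)dihydrofuran-2(3H)-one | O=C1OC[C@H](Cc2cc(OC)c(OCc3ccccc3)c(OC)c2)[C@H]1Cc4ccc(OC)c(OC)c4
F7 | step 1 | diethyl (2S,3R)-3-(3,4-dimethoxybenzyl)-2-hydroxysuccinate | CCOC(=O)[C@H](Cc1ccc(OC)c(OC)c1)[C@H](O)C(=O)OCC
F8 | step 1 | ethyl (2R,3S)-2-(3,4-dimethoxybenzyl)-3,4-dihydroxybutanoate | CCOC(=O)[C@H](Cc1ccc(OC)c(OC)c1)[C@H](O)CO
F9 | step 1 | (3R,4S)-3-(3,4-dimethoxybenzyl)-4-hydroxydihydrofuran-2(3H)-one | O=C1OC[C@@H](O)[C@H]1Cc1ccc(OC)c(OC)c1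
F10 | step 1 | (3R,4S)-4-[(5,7-di-tert-butyl-3-phenyl-2,3-dihydrobenzo[d]oxazol-2-yl)oxy]-3-(3,4-dimethoxybenzyl)dihydrofuran-2(3H)-one | CC(C)(C)c1cc(C(C)(C)C)c2OC(O[C@@H]3COC(=O)[C@@H]3Cc4ccc(OC)c(OC)c4)N(c5ccccc5)c2c1
F11 | step 2 | 2,6-dimethoxy-4-[(phenylsulfonyl)methyl]phenol | COc1cc(CS(=O)(=O)c2ccccc2)cc(OC)c1O
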